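In a one-step world a portion of substrate dies away as a plain exponential, so product is one minus the mean of those exponentials. One number then describes the flask. I call it the charge time constant: the time in which a portion's unreacted substrate shrinks by a factor e.

| flask | substrate | coupling partner | free catalyst | temperature | remark | time |
|---|---|---|---|---|---|---|
| red | 0.50 M (in portions, 3) | 0.26 M | 0.50 mM | −5 °C | run made earlier; portions every 15 h |  |
| grey | 0.50 M (in portions, 3) | 1.1 M | 0.50 mM | 20 °C | run made earlier; portions every 15 h |  |
| south-east | 0.50 M | 0.525 M | 0.50 mM | 0 °C | everything together at the start | 3.0 d |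
| south-west | 0.50 M (in portions, 3) | 0.525 M | 0.50 mM | 40 °C | the portions of substrate follow each other after 15 h, the first at the start | 3.0 d |

- red (time / d: product / %): 3.00: 0; 6.00: 5; 10.0: 3; 12.0: 4; 15.0: 7; 20.0: 8; 25.0: 11
- grey (time / d: product / %): 0.333: 5; 0.833: 5; 1.67: 13; 3.00: 24; 5.00: 41; 6.00: 45

(standard deviation of a reading: 2 percentage points)



- the flask that ends with the higher amount of product, in percent of the substrate charged, or "neither" when 2 percentage points or less lies between them (south-east / south-west / neither)
- final product, as a percentage of the substrate charged, in south-east
- final product, as a percentage of the substrate charged, in south-west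

With 3 equal portions evenly spaced and all in, the mean age of the charge is clock time less one interval. Grey's last reading, 45% at 6.00 d, therefore gave me 8.99 d, and red's last, 11% at 25.0 d, gave 209 d. These runs differ in partner and in temperature. I put the whole ratio on temperature, which was a choice, and it read as an activation energy of 82.3 kJ mol⁻¹.

Then I climbed the ladder, fastest rung first. The charge time constant of south-west came to 1.04 d, longer than the 15 h between portions, so there the portions overlap. The flask time 3.0 d spans 2.88 such constants, and summing the exponentials gave me 88.5%. Grey's constant, longer than that time, comes next. South-east's, 106 d, is far longer than its time, so I reckoned that flask on a straight line, with 2.78% conversion, hardly any. Red's constant, longer than the others, tops the ladder.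

The forecast chose south-west, with 4.5% (2.5% to 7%) in south-east and 35% (22% to 65%) in south-west. It took the rate as first order in partner, warning that “the two runs differ in both partner and temperature”. My south-east figure stood below its value, and my south-west figure above its value.

The flasks gave 2.30% in south-east and 71.6% in south-west, so south-west made more.

    catalyst intermediate D → free catalyst + product (k = 68.0 h⁻¹, Ea = 88.0 kJ mol⁻¹)
    catalyst intermediate C ⇌ by-product + catalyst intermediate D (K = 0.510 M, k = 4600 h⁻¹, Ea = 80.0 kJ mol⁻¹, ΔH = −50.0 kJ mol⁻¹)
    catalyst intermediate A ⇌ catalyst intermediate B (K = 6.60, k = 420 h⁻¹, Ea = 83.0 kJ mol⁻¹, ΔH = −43.0 kJ mol⁻¹)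
    coupling partner + catalyst intermediate B ⇌ catalyst intermediate C (K = 1.70 L mol⁻¹, k = 99.0 L mol⁻¹ h⁻¹, Ea = 56.0 kJ mol⁻¹, ΔH = −14.0 kJ mol⁻¹)
    substrate + free catalyst → catalyst intermediate A (k = 210 L mol⁻¹ h⁻¹, Ea = 60.0 kJ mol⁻¹)
    (constants at 40 °C)

At 3.00 d in south-west, substrate's half-life through capture by free catalyst was 1.4 d, a time constant of 2.05 d, twice my 1.04 d. With the catalyst charge counted as free, that half-life in south-west is 0.28 d, but at 3.00 d 19.4% of the catalyst charged stood free, and catalyst intermediate B, the resting state, held 56.2%.

Take south-west read at 30 h, just before its last portion. With 1.04 d, the two portions then in the flask give 38.4% of the whole charge as product, and that flask held 35.7%.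

The runs are calculated with constants of no real substance; noise was put on by code.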